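## Retrosynthetic overview

1. Target ⇐ (S)-selective reduction of the side-chain ketone of a 1,3-diketone (acetyl-cyclopentanone).
2. 1,3-Diketone ⇐ Lewis-acid 1,2-acyl shift of a cadinane 4,5-epoxy-3-ketone carrying both esters (six → five contraction of ring A, cadinane → oplopane).
3. Epoxy-ketone diester ⇐ cadina-4,10(14)-dien-3-one by enone epoxidation, C2 enolate hydroxylation, SeO2 hydroxylation at C9 and two acylations.
4. Cadinadienone ⇐ bisabolane ketone (10-prenylcarvone) by C6–C7 ring closure (the 1,10-closure of cadinane biosynthesis), run as a 6-exo radical cyclisation of the γ-bromo-enone.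
5. Bisabolane ⇐ (R)-carvone + allyl unit + 2-methylbut-2-ene. Ring order: A (from carvone), then B (C6–C7), then contraction of A.

Assumption: the SMILES is read literally ((R)-2-methylbutanoate, (E)-3-methylpent-2-enoate); cadinane numbering (C1/C6 ring fusion, C15 on C4, isopropyl on C7, C14 on C10) is used for the decalins and kept for the same atoms afterwards; α = face of H-1, β = face of H-6.

## Route

Step 1
Reactants: 1 (R)-(−)-carvone
Product: 2 (5R)-5-(3-chloroprop-1-en-2-yl)-2-methylcyclohex-2-en-1-one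
Conditions: Ca(OCl)2, CO2 (dry ice), CH2Cl2–H2O, 0 °C
Reagents that add atoms: calcium hypochlorite, [Ca+2].[O-]Cl.[O-]Cl
Why: Ene-type allylic chlorination by HOCl attacks only the electron-rich isopropenyl group (the enone alkene is deactivated) and shifts the double bond within the 2-propenyl unit, leaving the stereocentre untouched.

Step 2
Reactants: 2 (5R)-5-(3-chloroprop-1-en-2-yl)-2-methylcyclohex-2-en-1-one; 3 allyltributylstannane
Product: 4 (5R)-5-(hexa-1,5-dien-2-yl)-2-methylcyclohex-2-en-1-one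
Conditions: Pd2(dba)3 (2.5 mol %), P(2-furyl)3 (10 mol %), THF, 60 °C
Reagents that add atoms: none
Why: Stille allyl–allyl cross-coupling; both allyl partners have equivalent termini, so only one 1,5-diene can form, and the enone is tolerated.

Step 3
Reactants: 4 (5R)-5-(hexa-1,5-dien-2-yl)-2-methylcyclohex-2-en-1-one; 5 2-methylbut-2-ene
Product: 6 (5R)-2-methyl-5-(6-methylhepta-1,5-dien-2-yl)cyclohex-2-en-1-one
Conditions: Grubbs II (5 mol %), 2-methylbut-2-ene/CH2Cl2, 40 °C
Reagents that add atoms: none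
Why: Olefin cross-metathesis converts only the monosubstituted alkene into the prenyl-type trisubstituted alkene; the 1,1-disubstituted alkene and the enone are inert to the catalyst.

Step 4
Reactants: 6 (5R)-2-methyl-5-(6-methylhepta-1,5-dien-2-yl)cyclohex-2-en-1-one
Product: 8 (4RS,5R)-4-bromo-2-methyl-5-(6-methylhepta-1,5-dien-2-yl)cyclohex-2-en-1-one, via silyl dienol ether 7 (not isolated)
Conditions: FeCl3 (5 mol %), MeMgBr, Et2O, −20 °C; TMSCl, Et3N, HMPA; then NBS, THF, −78 °C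
Reagents that add atoms: N-bromosuccinimide, O=C1CCC(=O)N1Br; chlorotrimethylsilane, C[Si](C)(C)Cl (silyl group of intermediate 7 only)
Why: Fe-catalysed Grignard (Kharasch-type) γ-deprotonation gives the through-conjugated dienolate, trapped as the linear silyl dienol ether, which NBS brominates at the γ-carbon (C6 of the later cadinane) because the α-carbon carries the methyl group; the configuration of the C–Br carbon does not matter.

Step 5
Reactants: 8 (4RS,5R)-4-bromo-2-methyl-5-(6-methylhepta-1,5-dien-2-yl)cyclohex-2-en-1-one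
Product: 9 (1S,6S,7R)-cadina-4,10(14)-dien-3-one
Conditions: Bu3SnH (syringe pump), AIBN (cat.), PhH (5 mM), 80 °C; then NaOMe (cat.), MeOH, rt
Reagents that add atoms: none
Why: Tin-hydride radical chain: the γ-keto allyl radical closes 6-exo-trig onto the prenyl alkene (C6–C7 bond) through a chair transition state with the ring-A bond at C1 and the CMe2 terminus equatorial (sets C7 relative to C1), the tertiary radical is reduced to the isopropyl group, and NaOMe equilibrates the γ-centre C6 to the trans-fused cadinane.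

Step 6
Reactants: 9 (1S,6S,7R)-cadina-4,10(14)-dien-3-one
Product: 10 (1S,4R,5R,6R,7R)-4,5-epoxycadin-10(14)-en-3-one
Conditions: 30% H2O2, NaOH (cat.), MeOH, 0 °C
Reagents that add atoms: hydrogen peroxide, OO
Why: Weitz–Scheffer nucleophilic epoxidation touches only the enone; hydroperoxide adds axially to C5 anti to the axial H-6, giving the 4α,5α-epoxide.

Step 7
Reactants: 10 (1S,4R,5R,6R,7R)-4,5-epoxycadin-10(14)-en-3-one
Product: 12 (1S,2R,4R,5R,6R,7R)-4,5-epoxy-2-hydroxycadin-10(14)-en-3-one, via sodium enolate 11 (not isolated)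
Conditions: NaHMDS, THF, −78 °C; then 2-(phenylsulfonyl)-3-phenyloxaziridine, −78 °C; NH4Cl
Reagents that add atoms: 2-(phenylsulfonyl)-3-phenyloxaziridine (Davis reagent), O=S(=O)(N1OC1c1ccccc1)c1ccccc1; sodium hexamethyldisilazide, [Na]N([Si](C)(C)C)[Si](C)(C)C (sodium of intermediate 11 only)
Why: Davis enolate hydroxylation; C2 is the only enolisable position (C4 is fully substituted), and the oxidant attacks axially, anti to the axial H-1, giving the 2β (axial, 2R) alcohol under kinetic control.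

Step 8
Reactants: 12 (1S,2R,4R,5R,6R,7R)-4,5-epoxy-2-hydroxycadin-10(14)-en-3-one; 13 (R)-2-methylbutanoic acid
Product: 14 (1S,2R,4R,5R,6R,7R)-4,5-epoxy-3-oxocadin-10(14)-en-2-yl (2R)-2-methylbutanoate
Conditions: DCC, DMAP (cat.), CH2Cl2, 0 °C → rt
Reagents that add atoms: none
Why: Steglich esterification under near-neutral conditions acylates the α-ketol without epimerising C2 or the acid α-centre.

Step 9
Reactants: 14 (1S,2R,4R,5R,6R,7R)-4,5-epoxy-3-oxocadin-10(14)-en-2-yl (2R)-2-methylbutanoate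
Product: 15 (1S,2R,4R,5R,6R,7R,9S)-4,5-epoxy-9-hydroxy-3-oxocadin-10(14)-en-2-yl (2R)-2-methylbutanoate
Conditions: SeO2 (0.3 equiv), t-BuOOH, CH2Cl2, rt
Reagents that add atoms: tert-butyl hydroperoxide, CC(C)(C)OO (oxygen relayed by catalytic selenium dioxide, O=[Se]=O)
Why: Sharpless SeO2 allylic hydroxylation (ene reaction then [2,3]-shift) of the exocyclic methylene prefers the allylic CH2 (C9) over the ring-fusion CH (C1) and replaces the axial H-9α suprafacially, giving the axial 9α (9S) alcohol with the C10=C14 bond restored.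

Step 10
Reactants: 15 (1S,2R,4R,5R,6R,7R,9S)-4,5-epoxy-9-hydroxy-3-oxocadin-10(14)-en-2-yl (2R)-2-methylbutanoate; 16 (2E)-3-methylpent-2-enoic acid
Product: 18 (1S,2R,4R,5R,6R,7R,9S)-4,5-epoxy-2-{[(2R)-2-methylbutanoyl]oxy}-3-oxocadin-10(14)-en-9-yl (2E)-3-methylpent-2-enoate, via mixed anhydride 17 (not isolated)
Conditions: 16, 2,4,6-Cl3C6H2COCl, Et3N, THF, rt; then 15, DMAP (cat.), PhMe, rt
Reagents that add atoms: 2,4,6-trichlorobenzoyl chloride, O=C(Cl)c1c(Cl)cc(Cl)cc1Cl (aroyl group of intermediate 17 only)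
Why: Yamaguchi esterification acylates the hindered axial allylic alcohol with retention at C9 and keeps the (E)-enoate geometry.

Step 11
Reactants: 18 (1S,2R,4R,5R,6R,7R,9S)-4,5-epoxy-2-{[(2R)-2-methylbutanoyl]oxy}-3-oxocadin-10(14)-en-9-yl (2E)-3-methylpent-2-enoate
Product: 19 (1R,3R,3aS,5S,7R,7aR)-1-acetyl-4-methylidene-3-{[(2R)-2-methylbutanoyl]oxy}-2-oxo-7-(propan-2-yl)octahydro-1H-inden-5-yl (2E)-3-methylpent-2-enoate (1,3-diketone, largely enolised)
Conditions: BF3·OEt2 (0.3 equiv), CH2Cl2, −78 → −20 °C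
Reagents that add atoms: none
Why: Lewis-acid rearrangement of an α,β-epoxy ketone (House/Meinwald-type semipinacol): the epoxide opens at C5 (β to the carbonyl), the C3 acyl carbon migrates from C4 to C5 with oxygen push from C4, contracting ring A to the cyclopentanone and releasing C4 as the acetyl ketone; C5 is a 1,3-dicarbonyl centre and is not fixed here.

Step 12
Reactants: 19 (1R,3R,3aS,5S,7R,7aR)-1-acetyl-4-methylidene-3-{[(2R)-2-methylbutanoyl]oxy}-2-oxo-7-(propan-2-yl)octahydro-1H-inden-5-yl (2E)-3-methylpent-2-enoate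
Product: 20 (1R,3R,3aS,5S,7R,7aR)-1-[(1S)-1-hydroxyethyl]-4-methylidene-3-{[(2R)-2-methylbutanoyl]oxy}-2-oxo-7-(propan-2-yl)octahydro-1H-inden-5-yl (2E)-3-methylpent-2-enoate
Conditions: Prelog-selective ketoreductase (purified ADH, e.g. Rhodococcus ruber type), NAD(P)H (cat.), i-PrOH (10% v/v), phosphate buffer pH 7, 30 °C
Reagents that add atoms: none
Why: Enzymatic ketone reduction: the ADH accepts the unhindered methyl ketone and not the flanked ring ketone, delivering hydride by the Prelog rule to give the (S)-carbinol, while the epimerisable C5 settles with the side chain trans to C7 (cis to H-6), the more stable arrangement on the trans-hydrindanone.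

## Compound list

1 | (R)-(−)-carvone, (5R)-2-methyl-5-(prop-1-en-2-yl)cyclohex-2-en-1-one | C=C(C)[C@H]1CC(=O)C(C)=CC1 | starting material
2 | (5R)-5-(3-chloroprop-1-en-2-yl)-2-methylcyclohex-2-en-1-one | C=C(CCl)[C@H]1CC(=O)C(C)=CC1 | intermediate
3 | allyltributylstannane | C=CC[Sn](CCCC)(CCCC)CCCC | starting material
4 | (5R)-5-(hexa-1,5-dien-2-yl)-2-methylcyclohex-2-en-1-one | C=CCCC(=C)[C@H]1CC(=O)C(C)=CC1 | intermediate
5 | 2-methylbut-2-ene | CC=C(C)C | starting material
6 | (5R)-2-methyl-5-(6-methylhepta-1,5-dien-2-yl)cyclohex-2-en-1-one | CC(C)=CCCC(=C)[C@H]1CC(=O)C(C)=CC1 | intermediate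
7 | trimethyl{[(5S)-2-methyl-5-(6-methylhepta-1,5-dien-2-yl)cyclohexa-1,3-dien-1-yl]oxy}silane (carvone configuration retained) | CC(C)=CCCC(=C)[C@H]1CC(O[Si](C)(C)C)=C(C)C=C1 | intermediate (not isolated)
8 | (4RS,5R)-4-bromo-2-methyl-5-(6-methylhepta-1,5-dien-2-yl)cyclohex-2-en-1-one | CC(C)=CCCC(=C)[C@H]1CC(=O)C(C)=CC1Br | intermediate
9 | (1S,6S,7R)-cadina-4,10(14)-dien-3-one (trans-fused, isopropyl equatorial) | C=C1[C@@H]2[C@H](C=C(C)C(=O)C2)[C@@H](C(C)C)CC1 | intermediate
10 | (1S,4R,5R,6R,7R)-4,5-epoxycadin-10(14)-en-3-one (4α,5α-epoxide) | C=C1[C@@H]2[C@H]([C@H]3O[C@@]3(C)C(=O)C2)[C@@H](C(C)C)CC1 | intermediate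
11 | sodium enolate of 10 (C2=C3–ONa; other centres as in 10) | C=C1[C@@H]2[C@H]([C@H]3O[C@@]3(C)C(O[Na])=C2)[C@@H](C(C)C)CC1 | intermediate (not isolated)
12 | (1S,2R,4R,5R,6R,7R)-4,5-epoxy-2-hydroxycadin-10(14)-en-3-one | C=C1[C@@H]2[C@H]([C@H]3O[C@@]3(C)C(=O)[C@@H]2O)[C@@H](C(C)C)CC1 | intermediate
13 | (R)-2-methylbutanoic acid | CC[C@@H](C)C(=O)O | starting material
14 | (1S,2R,4R,5R,6R,7R)-4,5-epoxy-3-oxocadin-10(14)-en-2-yl (2R)-2-methylbutanoate | C=C1[C@@H]2[C@H]([C@H]3O[C@@]3(C)C(=O)[C@@H]2OC(=O)[C@H](C)CC)[C@@H](C(C)C)CC1 | intermediate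
15 | (1S,2R,4R,5R,6R,7R,9S)-4,5-epoxy-9-hydroxy-3-oxocadin-10(14)-en-2-yl (2R)-2-methylbutanoate | C=C1[C@@H]2[C@H]([C@H]3O[C@@]3(C)C(=O)[C@@H]2OC(=O)[C@H](C)CC)[C@@H](C(C)C)C[C@@H]1O | intermediate
16 | (2E)-3-methylpent-2-enoic acid | CC/C(C)=C/C(=O)O | starting material
17 | (2E)-3-methylpent-2-enoic 2,4,6-trichlorobenzoic anhydride | CC/C(C)=C/C(=O)OC(=O)c1c(Cl)cc(Cl)cc1Cl | intermediate (not isolated)
18 | (1S,2R,4R,5R,6R,7R,9S)-4,5-epoxy-2-{[(2R)-2-methylbutanoyl]oxy}-3-oxocadin-10(14)-en-9-yl (2E)-3-methylpent-2-enoate | C=C1[C@@H]2[C@H]([C@H]3O[C@@]3(C)C(=O)[C@@H]2OC(=O)[C@H](C)CC)[C@@H](C(C)C)C[C@@H]1OC(=O)/C=C(\C)CC | intermediate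
19 | (1R,3R,3aS,5S,7R,7aR)-1-acetyl-4-methylidene-3-{[(2R)-2-methylbutanoyl]oxy}-2-oxo-7-(propan-2-yl)octahydro-1H-inden-5-yl (2E)-3-methylpent-2-enoate | C=C1[C@@H]2[C@H]([C@H](C(C)=O)C(=O)[C@@H]2OC(=O)[C@H](C)CC)[C@@H](C(C)C)C[C@@H]1OC(=O)/C=C(\C)CC | intermediate
20 | (1R,3R,3aS,5S,7R,7aR)-1-[(1S)-1-hydroxyethyl]-4-methylidene-3-{[(2R)-2-methylbutanoyl]oxy}-2-oxo-7-(propan-2-yl)octahydro-1H-inden-5-yl (2E)-3-methylpent-2-enoate (CNP0224363.1) | C=C1[C@@H]2[C@H]([C@H]([C@H](C)O)C(=O)[C@@H]2OC(=O)[C@H](C)CC)[C@@H](C(C)C)C[C@@H]1OC(=O)/C=C(\C)CC | target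

## Step count and risks

Total steps: 12. Longest linear sequence: 12 (from 1).

Most likely to fail, first: step 5. The stabilised γ-keto allyl radical may be reduced by the tin hydride before it cyclises, or close with poor control at C7. The fallback is a closed-shell closure with halide return. From 8, catalytic ZnBr2·OEt2 in CH2Cl2 at −40 °C ionises the allylic bromide, the allyl cation is trapped at C6 by the prenyl alkene, and bromide returns to the tertiary cation, giving (1S,6S,7S)-11-bromocadina-4,10(14)-dien-3-one F1. Bu3SnH/Et3B at 0 °C then reduces only the tertiary C–Br bond, NaOMe equilibrates C6, and the route is rejoined at 9.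

Second: step 11. In the 4α,5α-epoxide the breaking C5–O bond is roughly antiperiplanar to H-6 and to the C4 methyl group, so hydride or methyl shift may compete with the acyl shift, and BF3 may ionise the allylic ester. The fallback is a two-stage semipinacol through a halohydrin. From 18, MgBr2·OEt2 in Et2O at 0 °C opens the epoxide at C5 with inversion to (1S,2R,4S,5S,6R,7R,9S)-5-bromo-4-hydroxy-2-{[(2R)-2-methylbutanoyl]oxy}-3-oxocadin-10(14)-en-9-yl (2E)-3-methylpent-2-enoate F2. Its equatorial C5–Br bond is antiperiplanar to the C3–C4 ring bond, and AgBF4 in CH2Cl2 at −20 °C then drives the acyl shift with loss of bromide, returning to the route at 19.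

Third: step 12. The enolised diketone may be a poor enzyme substrate, or the enzyme may give the wrong carbinol. The fallback is substrate-controlled reduction followed by stereochemical correction. From 19, Zn(BH4)2 in Et2O at −78 °C reduces the less hindered acetyl carbonyl; any 20 formed is kept, and the epimer (1R,3R,3aS,5S,7R,7aR)-1-[(1R)-1-hydroxyethyl]-4-methylidene-3-{[(2R)-2-methylbutanoyl]oxy}-2-oxo-7-(propan-2-yl)octahydro-1H-inden-5-yl (2E)-3-methylpent-2-enoate F3 is inverted by Mitsunobu reaction (HCO2H, PPh3, DIAD, THF, 0 °C) to the formate (1R,3R,3aS,5S,7R,7aR)-1-[(1S)-1-(formyloxy)ethyl]-4-methylidene-3-{[(2R)-2-methylbutanoyl]oxy}-2-oxo-7-(propan-2-yl)octahydro-1H-inden-5-yl (2E)-3-methylpent-2-enoate F4. KHCO3 in MeOH at 0 °C cleaves only the formate and gives 20.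

Further compounds
F1 | step 5 | (1S,6S,7S)-11-bromocadina-4,10(14)-dien-3-one | C=C1[C@@H]2[C@H](C=C(C)C(=O)C2)[C@@H](C(C)(C)Br)CC1
F2 | step 11 | (1S,2R,4S,5S,6R,7R,9S)-5-bromo-4-hydroxy-2-{[(2R)-2-methylbutanoyl]oxy}-3-oxocadin-10(14)-en-9-yl (2E)-3-methylpent-2-enoate | C=C1[C@@H]2[C@H]([C@H](Br)[C@@](C)(O)C(=O)[C@@H]2OC(=O)[C@H](C)CC)[C@@H](C(C)C)C[C@@H]1OC(=O)/C=C(\C)CC
F3 | step 12 | (1R,3R,3aS,5S,7R,7aR)-1-[(1R)-1-hydroxyethyl]-4-methylidene-3-{[(2R)-2-methylbutanoyl]oxy}-2-oxo-7-(propan-2-yl)octahydro-1H-inden-5-yl (2E)-3-methylpent-2-enoate | C=C1[C@@H]2[C@H]([C@H]([C@@H](C)O)C(=O)[C@@H]2OC(=O)[C@H](C)CC)[C@@H](C(C)C)C[C@@H]1OC(=O)/C=C(\C)CC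
F4 | step 12 | (1R,3R,3aS,5S,7R,7aR)-1-[(1S)-1-(formyloxy)ethyl]-4-methylidene-3-{[(2R)-2-methylbutanoyl]oxy}-2-oxo-7-(propan-2-yl)octahydro-1H-inden-5-yl (2E)-3-methylpent-2-enoate | C=C1[C@@H]2[C@H]([C@H]([C@H](C)OC=O)C(=O)[C@@H]2OC(=O)[C@H](C)CC)[C@@H](C(C)C)C[C@@H]1OC(=O)/C=C(\C)CC
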